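(The earlier runs and the new flask come from a simulation for substances that don't exist.)

Blue stops at 1.5 h and green at 5.0 h from the same charge, so we give their average lengths one denominator, the chains begun, and keep the books on initiator, which begins them.

the same everywhere: free monomer 20 mM; initiator 0.50 mM

|  | impurity | remark | time |
|---|---|---|---|
| epsilon | 0.050 mM | run made earlier |  |
| beta | 0.075 mM | run made earlier |  |
| blue | 0.10 mM |  | 1.5 h |
| green | 0.10 mM |  | 5.0 h |

| run | time / min | monomer in chains / % |
|---|---|---|
| epsilon | 6.00 | 1.1 |
| epsilon | 15.0 | 5.1 |
| epsilon | 30.0 | 11.1 |
| epsilon | 50.0 | 15.9 |
| epsilon | 60.0 | 18.3 |
| epsilon | 80.0 | 20.7 |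
| epsilon | 120 | 25.7 |
| beta | 8.00 | 2.5 |
| beta | 12.0 | 3.3 |
| beta | 20.0 | 7.0 |
| beta | 30.0 | 10.8 |
| beta | 50.0 | 15.3 |
| beta | 80.0 | 20.2 |
| beta | 120 | 24.1 |

(readings scatter by 0.3 percentage points)

- the average divides the monomer in chains by the number of chains begun, living and dead together
- what was read earlier has a scatter of 0.3 percentage points, one standard deviation
- steps under discussion: free monomer + initiator -> living end + monomer in chains; free monomer + living end -> monomer in chains + living end; 2 living end -> dead end A; monomer in chains + living end -> free monomer + living end; initiator + impurity -> spent initiator B
- the earlier runs do not show the number of chains; that part of a forecast is a guess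

1. which of the two ends with the longer chains by the average number of monomer units in a chain (chains begun, living or dead) ("neither" if they lie within 10%) (blue / green / neither)
2. average number of monomer units in a chain (chains begun, living or dead) at the end, blue
3. average number of monomer units in a chain (chains begun, living or dead) at the end, green

We define the chain budget C as the initiator charged less the impurity charged, 0.400 mM. The one-for-one debit is our guess: the earlier runs do not show the number of chains.

| Entry, blue and green | Initiator |
|---|---|
| Charged | 0.50 mM |
| To spent initiator B | 0.10 mM |
| Left to begin chains, C | 0.400 mM |

Two living ends joining into dead end A move chains between columns, but each stays counted as begun. We therefore reckon the length as X·cM/C, where X is the fraction of charged free monomer in chains and cM its charge.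

Between its readings, the beta run gives 21.2% at the blue time. We take that for blue, although beta holds less impurity, and reckon 10.6 units. To clear the margin, green needs 23.3%. Beta already reads 24.1% at 120 min, more than that, and was still rising, so we say green.

The forecast says green, with 10.2 for blue and 15 for green, judging that “impurity removes initiator nearly one-for-one”. Its blue length is lower than ours.

    free monomer + initiator → living end + monomer in chains (k = 3.90 /M/min)
    free monomer + living end → monomer in chains + living end, rate k2*[living end]*[free monomer] (k = 19.0 /M/min)
    2 living end → dead end A (k = 60.0 /M/min)
    monomer in chains + living end → free monomer + living end, rate k4*[living end] as long as [monomer in chains] is above zero (k = 0.0720 /min)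
    initiator + impurity → spent initiator B (k = 9200 /M/min)

The flask gives green, with 10.5 for blue and 15.8 for green. At 1.50 h, blue holds 0.0961 mM of living ends and 0.152 mM of dead end A, each dead end counting two chains, which makes 0.400 mM, close to C. Blue stopped at 50 min holds 15.0% monomer in chains and 2.2% of its initiator, so C less that initiator gives 7.70 units, and that flask stands at 7.70.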